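**Strategy.** Ring C of the flavanone is a β-aryloxy ketone, O1–C2–C3–C4(=O)–C4a–C8a. It is cut at C3–C4 and O1–C8a into a ring-A 1,3-dielectrophile, 2-fluoro-4,6-dimethoxybenzoyl chloride (acyl carbon C4, C–F carbon C8a), and a 1,3-dinucleophile, an (R)-β-silyloxy alkylzinc bromide (CH2Zn is C3, the silylated oxygen is O1) that already carries C2, ring B, the diaryl ether and the protected flavone. One pot joins them: Negishi acylation forms the ketone, which activates its ortho C–F bond for fluoride-triggered SNAr closure. No bond to C2 is made or broken, so the configuration from a CBS reduction passes unchanged into ring C.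

Key step: step 11

Remark: the stereocentre of the target is read as (2S). In the bromohydrin, its silyl ether and the organozinc the same spatial arrangement is named R, because CH2Br and CH2Zn outrank the aryl group. Compounds 1, 2, 5 and 12 are taken as purchasable.

**Step 1**
Reactants: 1 1-[2,4-bis(benzyloxy)-6-hydroxyphenyl]ethanone; 2 4-iodobenzaldehyde
Product: 3 (E)-1-[2,4-bis(benzyloxy)-6-hydroxyphenyl]-3-(4-iodophenyl)prop-2-en-1-one
Conditions: KOH (50% aq), EtOH/THF, rt
Reagents that add atoms: none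
Why: Claisen–Schmidt condensation, in which the methyl ketone enolate adds to the non-enolisable aldehyde and E1cB dehydration should give the E-enone, with benzyl ethers and the C–I bond inert to hydroxide.

**Step 2**
Reactants: 3 (E)-1-[2,4-bis(benzyloxy)-6-hydroxyphenyl]-3-(4-iodophenyl)prop-2-en-1-one
Product: 4 5,7-bis(benzyloxy)-2-(4-iodophenyl)-4H-chromen-4-one
Conditions: I2 (10 mol%), DMSO, 130 °C
Reagents that add atoms: none
Why: Iodine-mediated oxidative cyclisation of a 2'-hydroxychalcone (oxa-Michael closure, α-iodination and loss of HI, with DMSO as terminal oxidant) should give the flavone without touching the aryl iodide.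

**Step 3**
Reactants: 5 1-(3,4-dihydroxyphenyl)ethanone
Product: 6 1-[4-(benzyloxy)-3-hydroxyphenyl]ethanone
Conditions: BnBr (1.0 equiv), NaHCO3, NaI (cat.), DMF, 40 °C
Reagents that add atoms: benzyl bromide, BrCc1ccccc1
Why: Williamson ether synthesis in which hydrogencarbonate ionises only the more acidic 4-hydroxyl (para to the acetyl group), so benzylation should be regioselective and leave the 3-hydroxyl free.

**Step 4**
Reactants: 4 5,7-bis(benzyloxy)-2-(4-iodophenyl)-4H-chromen-4-one; 6 1-[4-(benzyloxy)-3-hydroxyphenyl]ethanone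
Product: 7 2-{4-[5-acetyl-2-(benzyloxy)phenoxy]phenyl}-5,7-bis(benzyloxy)-4H-chromen-4-one
Conditions: CuI (10 mol%), N,N-dimethylglycine hydrochloride (30 mol%), Cs2CO3, 1,4-dioxane, 90 °C
Reagents that add atoms: none
Why: Ullmann diaryl ether coupling with an amino acid ligand joins the aryl iodide and the ortho-alkoxy phenol under conditions that the chromone, benzyl ethers and methyl ketone should tolerate.

**Step 5**
Reactants: 7 2-{4-[5-acetyl-2-(benzyloxy)phenoxy]phenyl}-5,7-bis(benzyloxy)-4H-chromen-4-one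
Product: 9 5,7-bis(benzyloxy)-2-{4-[2-(benzyloxy)-5-(bromoacetyl)phenoxy]phenyl}-4H-chromen-4-one, via silyl enol ether 8 (not isolated)
Conditions: LiHMDS, TMSCl, THF, −78 °C; then NBS, −78 → 0 °C
Reagents that add atoms: N-bromosuccinimide, O=C1CCC(=O)N1Br
Why: α-Halogenation through a silyl enol ether: the methyl ketone is the only enolisable site, and the enol silane should react with NBS at low temperature far faster than the alkoxyarenes or flavone C3.

**Step 6**
Reactants: 9 5,7-bis(benzyloxy)-2-{4-[2-(benzyloxy)-5-(bromoacetyl)phenoxy]phenyl}-4H-chromen-4-one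
Product: 10 5,7-bis(benzyloxy)-2-(4-{2-(benzyloxy)-5-[(1R)-2-bromo-1-hydroxyethyl]phenoxy}phenyl)-4H-chromen-4-one
Conditions: (R)-2-methyl-CBS-oxazaborolidine (15 mol%), BH3·SMe2, THF, −20 °C; MeOH quench
Reagents that add atoms: none
Why: Corey–Bakshi–Shibata reduction, in which the (R)-catalyst delivers hydride with the aryl group as the large substituent to give the (R)-bromohydrin (the future 2S centre), the activated α-bromo ketone being reduced much faster than the vinylogous-ester carbonyl of the flavone.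

**Step 7**
Reactants: 10 5,7-bis(benzyloxy)-2-(4-{2-(benzyloxy)-5-[(1R)-2-bromo-1-hydroxyethyl]phenoxy}phenyl)-4H-chromen-4-one
Product: 11 5,7-bis(benzyloxy)-2-(4-{2-(benzyloxy)-5-[(1R)-2-bromo-1-(triethylsilyloxy)ethyl]phenoxy}phenyl)-4H-chromen-4-one
Conditions: TESOTf, 2,6-lutidine, CH2Cl2, −78 °C
Reagents that add atoms: triethylsilyl trifluoromethanesulfonate, CC[Si](CC)(CC)OS(=O)(=O)C(F)(F)F
Why: O-Silylation with a silyl triflate and a hindered pyridine base should outrun base-induced epoxide formation and caps O1 for the organozinc chemistry without touching the stereocentre.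

**Step 8**
Reactants: 12 1-fluoro-3,5-dimethoxybenzene
Product: 13 2-fluoro-4,6-dimethoxybenzaldehyde
Conditions: POCl3, DMF, 0 → 70 °C; aq NaOAc
Reagents that add atoms: N,N-dimethylformamide, CN(C)C=O; water, O
Why: Vilsmeier–Haack formylation, in which the chloroiminium ion should attack the position para to one methoxy and ortho to the other (the site between the two methoxy groups being more hindered), followed by hydrolysis to the aldehyde.

**Step 9**
Reactants: 13 2-fluoro-4,6-dimethoxybenzaldehyde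
Product: 14 2-fluoro-4,6-dimethoxybenzoic acid
Conditions: NaClO2, NaH2PO4, 2-methyl-2-butene, t-BuOH/H2O, rt
Reagents that add atoms: sodium chlorite, [Na+].[O-]Cl=O
Why: Pinnick oxidation converts the aldehyde to the acid while the alkene scavenger removes hypochlorite before it can chlorinate the electron-rich ring.

**Step 10**
Reactants: 14 2-fluoro-4,6-dimethoxybenzoic acid
Product: 15 2-fluoro-4,6-dimethoxybenzoyl chloride
Conditions: (COCl)2, DMF (cat.), CH2Cl2, 0 °C → rt
Reagents that add atoms: oxalyl chloride, O=C(Cl)C(=O)Cl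
Why: Acyl chloride formation through the chloroiminium catalyst from DMF and oxalyl chloride, under which methyl ethers and the C–F bond are inert.

**Step 11**
Reactants: 11 5,7-bis(benzyloxy)-2-(4-{2-(benzyloxy)-5-[(1R)-2-bromo-1-(triethylsilyloxy)ethyl]phenoxy}phenyl)-4H-chromen-4-one; 15 2-fluoro-4,6-dimethoxybenzoyl chloride
Product: 18 (2S)-2-{4-(benzyloxy)-3-[4-(5,7-bis(benzyloxy)-4-oxo-4H-chromen-2-yl)phenoxy]phenyl}-5,7-dimethoxychroman-4-one, via alkylzinc bromide 16 (not isolated), via silyloxy ketone 17 (not isolated)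
Conditions: Zn dust (activated with BrCH2CH2Br and TMSCl), I2 (5 mol%), DMA, 60 °C; then 15 (0.95 equiv), Pd(PPh3)4 (5 mol%), DMA/THF, 0 °C → rt; then CsF (4 equiv), rt
Reagents that add atoms: none
Why: Zinc inserts into the primary C–Br bond of 11 to give the β-silyloxy alkylzinc 16, which Pd(PPh3)4 couples with acyl chloride 15 (oxidative addition into C–Cl, transmetalation, reductive elimination) to form the C3–C4 bond of ketone 17; CsF then cleaves the O–Si bond and alkoxide O1 displaces fluoride at C8a by addition–elimination, the fluoride set free carrying the desilylation on. The closest known reaction types are the Negishi acylation of alkylzinc halides and the SNAr ring closure of 2-fluoroaryl ketones by a tethered oxygen nucleophile, as used for chromones and flavones. Ring C is closed by a six-membered addition–elimination at C8a, formally 6-endo with respect to the C8a=C4a bond conjugated to the new C4 ketone. No new stereocentre is formed: C2 keeps the configuration set in step 6 because no bond to it is made or broken, and the descriptor changes from R to S only through the CIP priorities. The step needs chemoselectivity (the organozinc must spare the flavone carbonyl, benzyl ethers and aryl fluoride, which the low basicity of RZnBr and the silyl cap on O1 should secure) and rate selectivity (closure must outrun retro-aldol cleavage and E1cB loss of O1, which the ortho-acyl activation of C–F, the two meta methoxy groups that do not deactivate C8a, and release of the alkoxide only as fast as fluoride cleaves the silyl ether should secure).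

**Step 12**
Reactants: 18 (2S)-2-{4-(benzyloxy)-3-[4-(5,7-bis(benzyloxy)-4-oxo-4H-chromen-2-yl)phenoxy]phenyl}-5,7-dimethoxychroman-4-one
Product: 19 (2S)-2-{3-[4-(5,7-dihydroxy-4-oxo-4H-chromen-2-yl)phenoxy]-4-hydroxyphenyl}-5-hydroxy-7-methoxychroman-4-one
Conditions: BCl3 (excess), pentamethylbenzene, CH2Cl2, −78 → 0 °C; MeOH quench
Reagents that add atoms: none
Why: Lewis-acid ether cleavage, in which BCl3 should remove the three benzyl groups as cations trapped by pentamethylbenzene and, through chelation between the C4 carbonyl and the peri oxygen, cleave only the 5-methoxy group of the flavanone, leaving the unchelated 7-methoxy group and, at low temperature, the C2 configuration intact.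

**Compound list**
1 | 1-[2,4-bis(benzyloxy)-6-hydroxyphenyl]ethanone | CC(=O)c1c(O)cc(OCc2ccccc2)cc1OCc1ccccc1 | starting material
2 | 4-iodobenzaldehyde | O=Cc1ccc(I)cc1 | starting material
3 | (E)-1-[2,4-bis(benzyloxy)-6-hydroxyphenyl]-3-(4-iodophenyl)prop-2-en-1-one | O=C(/C=C/c1ccc(I)cc1)c1c(O)cc(OCc2ccccc2)cc1OCc1ccccc1 | intermediate
4 | 5,7-bis(benzyloxy)-2-(4-iodophenyl)-4H-chromen-4-one | O=c1cc(-c2ccc(I)cc2)oc2cc(OCc3ccccc3)cc(OCc3ccccc3)c12 | intermediate
5 | 1-(3,4-dihydroxyphenyl)ethanone | CC(=O)c1ccc(O)c(O)c1 | starting material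
6 | 1-[4-(benzyloxy)-3-hydroxyphenyl]ethanone | CC(=O)c1ccc(OCc2ccccc2)c(O)c1 | intermediate
7 | 2-{4-[5-acetyl-2-(benzyloxy)phenoxy]phenyl}-5,7-bis(benzyloxy)-4H-chromen-4-one | CC(=O)c1ccc(OCc2ccccc2)c(Oc2ccc(-c3cc(=O)c4c(OCc5ccccc5)cc(OCc5ccccc5)cc4o3)cc2)c1 | intermediate
8 | 5,7-bis(benzyloxy)-2-(4-{2-(benzyloxy)-5-[1-(trimethylsilyloxy)ethenyl]phenoxy}phenyl)-4H-chromen-4-one (silyl enol ether) | C=C(O[Si](C)(C)C)c1ccc(OCc2ccccc2)c(Oc2ccc(-c3cc(=O)c4c(OCc5ccccc5)cc(OCc5ccccc5)cc4o3)cc2)c1 | intermediate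
9 | 5,7-bis(benzyloxy)-2-{4-[2-(benzyloxy)-5-(bromoacetyl)phenoxy]phenyl}-4H-chromen-4-one | O=C(CBr)c1ccc(OCc2ccccc2)c(Oc2ccc(-c3cc(=O)c4c(OCc5ccccc5)cc(OCc5ccccc5)cc4o3)cc2)c1 | intermediate
10 | 5,7-bis(benzyloxy)-2-(4-{2-(benzyloxy)-5-[(1R)-2-bromo-1-hydroxyethyl]phenoxy}phenyl)-4H-chromen-4-one | O[C@H](c1ccc(OCc2ccccc2)c(Oc2ccc(-c3cc(=O)c4c(OCc5ccccc5)cc(OCc5ccccc5)cc4o3)cc2)c1)CBr | intermediate
11 | 5,7-bis(benzyloxy)-2-(4-{2-(benzyloxy)-5-[(1R)-2-bromo-1-(triethylsilyloxy)ethyl]phenoxy}phenyl)-4H-chromen-4-one | CC[Si](CC)(CC)O[C@H](c1ccc(OCc2ccccc2)c(Oc2ccc(-c3cc(=O)c4c(OCc5ccccc5)cc(OCc5ccccc5)cc4o3)cc2)c1)CBr | intermediate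
12 | 1-fluoro-3,5-dimethoxybenzene | COc1cc(F)cc(OC)c1 | starting material
13 | 2-fluoro-4,6-dimethoxybenzaldehyde | COc1cc(F)c(C=O)c(OC)c1 | intermediate
14 | 2-fluoro-4,6-dimethoxybenzoic acid | COc1cc(F)c(C(=O)O)c(OC)c1 | intermediate
15 | 2-fluoro-4,6-dimethoxybenzoyl chloride | COc1cc(F)c(C(=O)Cl)c(OC)c1 | intermediate
16 | bromo{(2R)-2-[4-(benzyloxy)-3-{4-[5,7-bis(benzyloxy)-4-oxo-4H-chromen-2-yl]phenoxy}phenyl]-2-(triethylsilyloxy)ethyl}zinc | CC[Si](CC)(CC)O[C@H](c1ccc(OCc2ccccc2)c(Oc2ccc(-c3cc(=O)c4c(OCc5ccccc5)cc(OCc5ccccc5)cc4o3)cc2)c1)C[Zn]Br | intermediate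
17 | (3S)-3-[4-(benzyloxy)-3-{4-[5,7-bis(benzyloxy)-4-oxo-4H-chromen-2-yl]phenoxy}phenyl]-1-(2-fluoro-4,6-dimethoxyphenyl)-3-(triethylsilyloxy)propan-1-one | CC[Si](CC)(CC)O[C@H](c1ccc(OCc2ccccc2)c(Oc2ccc(-c3cc(=O)c4c(OCc5ccccc5)cc(OCc5ccccc5)cc4o3)cc2)c1)CC(=O)c1c(F)cc(OC)cc1OC | intermediate
18 | (2S)-2-{4-(benzyloxy)-3-[4-(5,7-bis(benzyloxy)-4-oxo-4H-chromen-2-yl)phenoxy]phenyl}-5,7-dimethoxychroman-4-one | COc1cc(OC)c2c(c1)O[C@H](c1ccc(OCc3ccccc3)c(Oc3ccc(-c4cc(=O)c5c(OCc6ccccc6)cc(OCc6ccccc6)cc5o4)cc3)c1)CC2=O | intermediate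
19 | (2S)-2-{3-[4-(5,7-dihydroxy-4-oxo-4H-chromen-2-yl)phenoxy]-4-hydroxyphenyl}-5-hydroxy-7-methoxychroman-4-one | COc1cc(O)c2c(c1)O[C@H](c1ccc(O)c(Oc3ccc(-c4cc(=O)c5c(O)cc(O)cc5o4)cc3)c1)CC2=O | target

**Total step count:** 12. **Longest linear sequence:** 8 steps (steps 1, 2, 4, 5, 6, 7, 11, 12).

**Steps most likely to fail**

1. Step 11. The alkylzinc may lose zinc silyloxide by β-elimination during insertion, acylation of the doubly ortho-substituted acyl chloride may be slow, and at the alkoxide stage retro-aldol cleavage or E1cB loss of O1 may compete with ring closure and erode yield or enantiopurity. The fallback sets out from 11 and 15 and comes back at 17 and then 18. A nickel-catalysed reductive cross-electrophile coupling (NiCl2(dme), 4,4′-di-tert-butyl-2,2′-bipyridine, Mn powder, DMA, 0 °C → rt) would join the alkyl bromide and the acyl chloride through a transient alkyl radical and an acylnickel species, with no preformed organozinc, and the same CsF closure would follow in the flask. No compound outside the list arises (F0).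

2. Step 12. The unchelated 7-methyl ether may be cleaved as well, benzyl cations may alkylate the phloroglucinol rings, and the boron chelate may open ring C by retro-oxa-Michael reaction and scramble C2. The fallback sets out from 13 and comes back at 19, moving the chelation-controlled demethylation to the achiral aldehyde. BCl3 (CH2Cl2, 0 °C) would cleave only the methoxy group ortho to the formyl group to give 2-fluoro-6-hydroxy-4-methoxybenzaldehyde F1. Benzylation (BnBr, K2CO3, DMF) would give 2-(benzyloxy)-6-fluoro-4-methoxybenzaldehyde F2. Pinnick oxidation would give 2-(benzyloxy)-6-fluoro-4-methoxybenzoic acid F3, and oxalyl chloride its acyl chloride 2-(benzyloxy)-6-fluoro-4-methoxybenzoyl chloride F4. The one-pot acylation and ring closure with 11 (through 16 and the 5-O-benzyl silyloxy ketone F5) would give the tetrabenzyl flavanone F6. Hydrogenolysis (H2, Pd/C, EtOAc/THF, rt) would then remove all four benzyl groups under neutral conditions to give 19.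

3. Step 4. Coupling of the hindered ortho-benzyloxy phenoxide may be sluggish, and the hot carbonate may cause self-condensation of the methyl ketone or reductive loss of iodine. The fallback sets out from 4 and 6 and comes back at 7. Miyaura borylation of 4 (B2pin2, PdCl2(dppf), KOAc, dioxane, 80 °C) would give 5,7-bis(benzyloxy)-2-[4-(4,4,5,5-tetramethyl-1,3,2-dioxaborolan-2-yl)phenyl]-4H-chromen-4-one F7. A Chan–Lam coupling with phenol 6 (Cu(OAc)2, pyridine, B(OH)3, 4 Å MS, MeCN, air, 60 °C) would then form the same C–O bond oxidatively, without carbonate base.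

**Further compounds**
F0 | step 11 | none | none
F1 | step 12 | 2-fluoro-6-hydroxy-4-methoxybenzaldehyde | COc1cc(O)c(C=O)c(F)c1
F2 | step 12 | 2-(benzyloxy)-6-fluoro-4-methoxybenzaldehyde | COc1cc(F)c(C=O)c(OCc2ccccc2)c1
F3 | step 12 | 2-(benzyloxy)-6-fluoro-4-methoxybenzoic acid | COc1cc(F)c(C(=O)O)c(OCc2ccccc2)c1
F4 | step 12 | 2-(benzyloxy)-6-fluoro-4-methoxybenzoyl chloride | COc1cc(F)c(C(=O)Cl)c(OCc2ccccc2)c1
F5 | step 12 | (3S)-1-[2-(benzyloxy)-6-fluoro-4-methoxyphenyl]-3-[4-(benzyloxy)-3-{4-[5,7-bis(benzyloxy)-4-oxo-4H-chromen-2-yl]phenoxy}phenyl]-3-(triethylsilyloxy)propan-1-one | CC[Si](CC)(CC)O[C@H](c1ccc(OCc2ccccc2)c(Oc2ccc(-c3cc(=O)c4c(OCc5ccccc5)cc(OCc5ccccc5)cc4o3)cc2)c1)CC(=O)c1c(F)cc(OC)cc1OCc1ccccc1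
F6 | step 12 | (2S)-5-(benzyloxy)-2-{4-(benzyloxy)-3-[4-(5,7-bis(benzyloxy)-4-oxo-4H-chromen-2-yl)phenoxy]phenyl}-7-methoxychroman-4-one | COc1cc(OCc2ccccc2)c2c(c1)O[C@H](c1ccc(OCc3ccccc3)c(Oc3ccc(-c4cc(=O)c5c(OCc6ccccc6)cc(OCc6ccccc6)cc5o4)cc3)c1)CC2=O
F7 | step 4 | 5,7-bis(benzyloxy)-2-[4-(4,4,5,5-tetramethyl-1,3,2-dioxaborolan-2-yl)phenyl]-4H-chromen-4-one | CC1(C)OB(c2ccc(-c3cc(=O)c4c(OCc5ccccc5)cc(OCc5ccccc5)cc4o3)cc2)OC1(C)C
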